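**Retrosynthetic overview**

1. Target ⇒ late Shi epoxidation of C3=C4 and acetylation at C13 of a 14-membered α-methylene lactone.
2. Lactone ⇒ MnO2 oxidative lactonisation of a macrocyclic 14,16-diol; the lactone is first made in the fragment union and is carried through the carbanion step as this diol.
3. 14-membered carbocycle ⇒ ring contraction of a 15-membered cyclic boronate complex (intramolecular lithiation–borylation, 1,2-shift of C9 from B to C8), which forms C8–C9 and sets C8.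
4. Open chain ⇒ indium Barbier union C1–C14 of an α-hydroxy aldehyde (C9–C14, boronate on C9) with a 2-(bromomethyl)enoate (C1–C8, carbamate on C8).
5. Ring order: butyrolactone (step 11, then opened) → 14-membered ring (step 14) → butyrolactone restored (step 15) → oxirane (step 17).

Assumptions: cembrane locants are used throughout (C1 = lactone β-carbon, C14 = lactone O–CH, C15 = lactone α-carbon, C16 = lactone C=O, C17 = exocyclic CH2); the target is read as 1S,3R,4R,8S,12S,13R,14R. 2,2-Dimethoxyacetaldehyde is used as the anhydrous monomer. Every carbon source, including CH2O, BrCH2Cl and Ac2O, has at most eight non-hydrogen atoms.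

**Route**

Step 1
Reactants: 1 2-methyl-2-vinyloxirane
Product: 2 (E)-4-chloro-2-methylbut-2-en-1-ol
Conditions: TiCl4, CH2Cl2, −85 °C; aq. NH4Cl
Reagents that add atoms: titanium tetrachloride, Cl[Ti](Cl)(Cl)Cl
Why: Lewis-acid opening of the vinyl epoxide with chloride delivery to the vinyl terminus (SN2′-type 1,4-opening) gives the E-trisubstituted allylic alcohol that fixes the later C3=C4 geometry.

Step 2
Reactants: 2 (E)-4-chloro-2-methylbut-2-en-1-ol; 3 methyl propiolate
Product: 4 methyl (E)-7-hydroxy-6-methylhept-5-en-2-ynoate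
Conditions: CuI (20 mol %), NaI (20 mol %), K2CO3, DMF, rt
Reagents that add atoms: none
Why: Copper-catalysed alkynyl–allyl coupling (alkylation of the copper acetylide) takes place at the unhindered primary allylic chloride without allylic transposition and gives the skipped enynoate.

Step 3
Reactants: 4 methyl (E)-7-hydroxy-6-methylhept-5-en-2-ynoate
Product: 5 methyl (E)-7-bromo-6-methylhept-5-en-2-ynoate
Conditions: CBr4, PPh3, CH2Cl2, 0 °C
Reagents that add atoms: carbon tetrabromide, BrC(Br)(Br)Br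
Why: Appel bromination turns the primary allylic alcohol into the bromide under neutral conditions that leave the ynoate untouched.

Step 4
Reactants: 6 (R)-but-3-yn-2-ol
Product: 7 (R)-but-3-yn-2-yl N,N-diisopropylcarbamate
Conditions: iPr2NC(O)Cl, Et3N, DMAP (cat.), toluene, 90 °C
Reagents that add atoms: N,N-diisopropylcarbamoyl chloride, CC(C)N(C(C)C)C(Cl)=O
Why: O-carbamoylation installs the Hoppe-type directing and leaving group without breaking the C–O bond, so the R configuration of the future C8 is kept.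

Step 5
Reactants: 7 (R)-but-3-yn-2-yl N,N-diisopropylcarbamate; 5 methyl (E)-7-bromo-6-methylhept-5-en-2-ynoate
Product: 9 methyl (5E,8E,10R)-10-(diisopropylcarbamoyloxy)-6-methylundeca-5,8-dien-2-ynoate, via alkenylzirconocene chloride 8 (not isolated)
Conditions: Cp2Zr(H)Cl, THF, rt; then 5, Pd(PPh3)4 (5 mol %), 0 °C → rt
Reagents that add atoms: none
Why: syn-Hydrozirconation gives the E-alkenylzirconium and palladium-catalysed alkenyl–allyl cross-coupling (Negishi type) joins it to the CH2 terminus of the allyl bromide with retention of both alkene geometries (C6=C7 and C3=C4).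

Step 6
Reactants: 9 methyl (5E,8E,10R)-10-(diisopropylcarbamoyloxy)-6-methylundeca-5,8-dien-2-ynoate
Product: 11 methyl (2Z,5E,8E,10R)-10-(diisopropylcarbamoyloxy)-2-(hydroxymethyl)-6-methylundeca-2,5,8-trienoate, via α-alumino enoate 10 (not isolated)
Conditions: DIBAL-H, HMPA, THF, 0 °C; CH2O (gas), −40 °C → rt; aq. Rochelle salt
Reagents that add atoms: formaldehyde, C=O
Why: Conjugate hydroalumination of the ynoate gives an α-alumino enoate that is captured by formaldehyde (aldol-type hydroxymethylation) to give the Baylis–Hillman-type allylic alcohol.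

Step 7
Reactants: 11 methyl (2Z,5E,8E,10R)-10-(diisopropylcarbamoyloxy)-2-(hydroxymethyl)-6-methylundeca-2,5,8-trienoate
Product: 12 methyl (2E,5E,8E,10R)-2-(bromomethyl)-10-(diisopropylcarbamoyloxy)-6-methylundeca-2,5,8-trienoate
Conditions: CBr4, PPh3, CH2Cl2, 0 °C
Reagents that add atoms: carbon tetrabromide, BrC(Br)(Br)Br
Why: Appel bromination gives the 2-(bromomethyl)enoate, whose C1=C15 geometry does not matter later because the derived allylindium equilibrates.

Step 8
Reactants: 13 (Z)-but-2-ene; 14 2,2-dimethoxyacetaldehyde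
Product: 17 (2R,3S)-1,1-dimethoxy-3-methylpent-4-en-2-ol, via (Z)-crotylpotassium 15 (not isolated), via (Z)-crotyl-B(Ipc)2 16 (not isolated)
Conditions: KOtBu, nBuLi, THF, −78 → −45 °C; (+)-Ipc2BOMe, −78 °C; BF3·OEt2; 14, −78 °C; NaOH, H2O2
Reagents that add atoms: none
Why: Brown asymmetric crotylboration through a closed chair transition state, in which the Z-crotyl unit gives the 12,13-syn relationship and the (+)-Ipc ligands (from (−)-α-pinene) direct Re-face attack, sets C13 as R and C12 as S.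

Step 9
Reactants: 17 (2R,3S)-1,1-dimethoxy-3-methylpent-4-en-2-ol
Product: 18 triethyl{[(2R,3S)-1,1-dimethoxy-3-methylpent-4-en-2-yl]oxy}silane
Conditions: TESCl, imidazole, DMF, 0 °C → rt
Reagents that add atoms: chlorotriethylsilane, CC[Si](Cl)(CC)CC
Why: Silyl protection removes the free hydroxyl, which would otherwise tie up the boron as an internal alkoxide complex in the homologation.

Step 10
Reactants: 18 triethyl{[(2R,3S)-1,1-dimethoxy-3-methylpent-4-en-2-yl]oxy}silane
Product: 20 2-[(4S,5R)-6,6-dimethoxy-4-methyl-5-(triethylsilyloxy)hexyl]-4,4,5,5-tetramethyl-1,3,2-dioxaborolane, via primary boronic ester 19 (not isolated)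
Conditions: HBpin, [Ir(cod)Cl]2 (1.5 mol %), dppm (3 mol %), THF, rt; then BrCH2Cl, nBuLi, −78 °C → rt
Reagents that add atoms: pinacolborane, B1OC(C)(C)C(C)(C)O1; bromochloromethane, ClCBr
Why: Iridium-catalysed anti-Markovnikov hydroboration gives the terminal boronic ester, and Matteson homologation with LiCH2Cl (a 1,2-metallate shift) inserts the C9 methylene.

Step 11
Reactants: 20 2-[(4S,5R)-6,6-dimethoxy-4-methyl-5-(triethylsilyloxy)hexyl]-4,4,5,5-tetramethyl-1,3,2-dioxaborolane; 12 methyl (2E,5E,8E,10R)-2-(bromomethyl)-10-(diisopropylcarbamoyloxy)-6-methylundeca-2,5,8-trienoate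
Product: 23 (1S,3E,6E,8R,12S,13R,14R)-8-(diisopropylcarbamoyloxy)-13-hydroxy-9-(pinacolboryl)-8,9-secocembra-3,6,15(17)-trien-16,14-olide, via hydroxy aldehyde 21 (not isolated), via hydroxy ester 22 (not isolated)
Conditions: 20, Amberlyst 15, THF/H2O, 40 °C, filter; 12, In powder, THF/H2O, rt; extract; PPTS (cat.), CH2Cl2, rt
Reagents that add atoms: water, O
Why: Acetal and silyl ether hydrolysis frees the α-hydroxy aldehyde, whose indium-mediated Barbier allylation in water runs under chelation control (13,14-syn) with syn simple diastereoselection (1S,14R), and kinetic γ-lactonisation then gives the cis-disubstituted α-methylene lactone.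

Step 12
Reactants: 23 (1S,3E,6E,8R,12S,13R,14R)-8-(diisopropylcarbamoyloxy)-13-hydroxy-9-(pinacolboryl)-8,9-secocembra-3,6,15(17)-trien-16,14-olide
Product: 24 (1S,3E,6E,8R,12S,13R,14R)-8-(diisopropylcarbamoyloxy)-9-(pinacolboryl)-13-(triethylsilyloxy)-8,9-secocembra-3,6,15(17)-trien-16,14-olide
Conditions: TESCl, imidazole, DMAP (cat.), DMF, rt
Reagents that add atoms: chlorotriethylsilane, CC[Si](Cl)(CC)CC
Why: Silylation of the only free hydroxyl marks O13 apart from O14, so that the later re-lactonisation can only close onto O14.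

Step 13
Reactants: 24 (1S,3E,6E,8R,12S,13R,14R)-8-(diisopropylcarbamoyloxy)-9-(pinacolboryl)-13-(triethylsilyloxy)-8,9-secocembra-3,6,15(17)-trien-16,14-olide
Product: 25 (1S,3E,6E,8R,12S,13R,14R)-8-(diisopropylcarbamoyloxy)-9-(pinacolboryl)-13-(triethylsilyloxy)-8,9-secocembra-3,6,15(17)-triene-14,16-diol
Conditions: DIBAL-H (4 equiv), CH2Cl2, −78 → 0 °C; aq. Rochelle salt
Reagents that add atoms: none
Why: DIBAL-H 1,2-reduction of the lactone to the 2-methylene-1,4-diol removes the base-sensitive Michael acceptor before the carbanion step, while the hindered carbamate and the boronic ester survive.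

Step 14
Reactants: 25 (1S,3E,6E,8R,12S,13R,14R)-8-(diisopropylcarbamoyloxy)-9-(pinacolboryl)-13-(triethylsilyloxy)-8,9-secocembra-3,6,15(17)-triene-14,16-diol
Product: 30 (1S,3E,6E,8S,12S,13R,14R)-13-(triethylsilyloxy)cembra-3,6,15(17)-triene-8,14,16-triol, via bis-TMS ether 26 (not isolated), via 8-lithio carbamate 27 (not isolated), via cyclic lithium boronate 28 (not isolated), via tertiary boronic ester 29 (not isolated)
Conditions: (Me3Si)2NH, TMSCl (cat.), CH2Cl2, rt, evaporate; syringe-pump addition (10 h) to LiTMP (3 equiv, from TMP and nBuLi), Et2O/TMEDA, −78 °C, 2 mM; MeOH, −78 → 35 °C; NaOH, H2O2, THF, 0 °C; K2CO3 (cat.), MeOH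
Reagents that add atoms: hydrogen peroxide, OO
Why: Proposed new method: a macrocyclising in situ lithiation–borylation in which LiTMP, which does not add irreversibly to the boronic ester, deprotonates the allylic carbamate with retention, the tethered pinacol boronate traps the carbanion at the α-carbon with retention to give a fifteen-membered cyclic boronate complex, and antiperiplanar 1,2-migration of C9 from boron to C8 with loss of the carbamate contracts the ring to the fourteen-membered carbocycle, so that stereoretentive C–B oxidation gives the 8S tertiary allylic alcohol; the closest known reaction type is the intermolecular lithiation–borylation of secondary allylic carbamates with boronic esters (1,2-metallate rearrangement), which has not been used intramolecularly to close a macrocycle.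

Step 15
Reactants: 30 (1S,3E,6E,8S,12S,13R,14R)-13-(triethylsilyloxy)cembra-3,6,15(17)-triene-8,14,16-triol
Product: 32 (1S,3E,6E,8S,12S,13R,14R)-8-hydroxy-13-(triethylsilyloxy)cembra-3,6,15(17)-trien-16,14-olide, via lactol 31 (not isolated)
Conditions: MnO2 (20 equiv), CH2Cl2, rt
Reagents that add atoms: none
Why: MnO2 oxidises only the primary allylic alcohol, the enal closes with the C14 hydroxyl to the five-membered lactol and this is oxidised further (oxidative lactonisation), which restores the α-methylene-γ-butyrolactone without touching the tertiary alcohol.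

Step 16
Reactants: 32 (1S,3E,6E,8S,12S,13R,14R)-8-hydroxy-13-(triethylsilyloxy)cembra-3,6,15(17)-trien-16,14-olide
Product: 34 (1S,3E,6E,8S,12S,13R,14R)-13-acetoxy-8-hydroxycembra-3,6,15(17)-trien-16,14-olide, via 13-alcohol 33 (not isolated)
Conditions: Bu4NF, AcOH, THF, 0 °C; then Ac2O, pyridine, DMAP (cat.), rt
Reagents that add atoms: acetic anhydride, CC(=O)OC(C)=O
Why: Buffered fluoride desilylation followed by DMAP-catalysed acetylation esterifies the secondary C13 hydroxyl and leaves the hindered tertiary C8 hydroxyl free.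

Step 17
Reactants: 34 (1S,3E,6E,8S,12S,13R,14R)-13-acetoxy-8-hydroxycembra-3,6,15(17)-trien-16,14-olide
Product: 35 (1S,3R,4R,6E,8S,12S,13R,14R)-13-acetoxy-3,4-epoxy-8-hydroxycembra-6,15(17)-dien-16,14-olide
Conditions: 1,2:4,5-di-O-isopropylidene-β-D-erythro-2,3-hexodiulo-2,6-pyranose (30 mol %), Oxone (2KHSO5·KHSO4·K2SO4, 1.2 equiv KHSO5), K2CO3, Bu4NHSO4, MeCN/CH2(OMe)2/H2O, 0 °C
Reagents that add atoms: potassium peroxymonosulfate, [K+].[O-]S(=O)(=O)OO
Why: Shi asymmetric epoxidation (chiral dioxirane, spiro transition state) attacks the electron-rich E-trisubstituted C3=C4 alkene in preference to the hindered C6=C7 alkene and the electron-poor exocyclic alkene, and the D-fructose-derived ketone delivers oxygen to the face that gives the 3R,4R epoxide.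

**Compound list**

1 | 2-methyl-2-vinyloxirane (racemic) | CC1(C=C)CO1 | starting material
2 | (E)-4-chloro-2-methylbut-2-en-1-ol | OC/C(C)=C/CCl | intermediate
3 | methyl propiolate | COC(=O)C#C | starting material
4 | methyl (E)-7-hydroxy-6-methylhept-5-en-2-ynoate | COC(=O)C#CC/C=C(\C)CO | intermediate
5 | methyl (E)-7-bromo-6-methylhept-5-en-2-ynoate | COC(=O)C#CC/C=C(\C)CBr | intermediate
6 | (R)-but-3-yn-2-ol | C[C@@H](O)C#C | starting material
7 | (R)-but-3-yn-2-yl N,N-diisopropylcarbamate | C[C@@H](OC(=O)N(C(C)C)C(C)C)C#C | intermediate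
8 | chlorobis(cyclopentadienyl)[(1E,3R)-3-(diisopropylcarbamoyloxy)but-1-en-1-yl]zirconium | C[C@@H](OC(=O)N(C(C)C)C(C)C)/C=C/[Zr](Cl)(C1C=CC=C1)C1C=CC=C1 | intermediate
9 | methyl (5E,8E,10R)-10-(diisopropylcarbamoyloxy)-6-methylundeca-5,8-dien-2-ynoate | COC(=O)C#CC/C=C(\C)C/C=C/[C@@H](C)OC(=O)N(C(C)C)C(C)C | intermediate
10 | methyl (2E,5E,8E,10R)-2-(diisobutylalumanyl)-10-(diisopropylcarbamoyloxy)-6-methylundeca-2,5,8-trienoate | COC(=O)/C([Al](CC(C)C)CC(C)C)=C\C/C=C(\C)C/C=C/[C@@H](C)OC(=O)N(C(C)C)C(C)C | intermediate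
11 | methyl (2Z,5E,8E,10R)-10-(diisopropylcarbamoyloxy)-2-(hydroxymethyl)-6-methylundeca-2,5,8-trienoate | COC(=O)/C(CO)=C\C/C=C(\C)C/C=C/[C@@H](C)OC(=O)N(C(C)C)C(C)C | intermediate
12 | methyl (2E,5E,8E,10R)-2-(bromomethyl)-10-(diisopropylcarbamoyloxy)-6-methylundeca-2,5,8-trienoate | COC(=O)/C(CBr)=C\C/C=C(\C)C/C=C/[C@@H](C)OC(=O)N(C(C)C)C(C)C | intermediate
13 | (Z)-but-2-ene | C/C=C\C | starting material
14 | 2,2-dimethoxyacetaldehyde | COC(OC)C=O | starting material
15 | (Z)-but-2-en-1-ylpotassium | C/C=C\C[K] | intermediate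
16 | (Z)-but-2-en-1-ylbis[(1S,2R,3S,5S)-2,6,6-trimethylbicyclo[3.1.1]heptan-3-yl]borane | C/C=C\CB([C@H]1C[C@H]2C[C@@H]([C@@H]1C)C2(C)C)[C@H]1C[C@H]2C[C@@H]([C@@H]1C)C2(C)C | intermediate
17 | (2R,3S)-1,1-dimethoxy-3-methylpent-4-en-2-ol | COC(OC)[C@H](O)[C@@H](C)C=C | intermediate
18 | triethyl{[(2R,3S)-1,1-dimethoxy-3-methylpent-4-en-2-yl]oxy}silane | COC(OC)[C@H](O[Si](CC)(CC)CC)[C@@H](C)C=C | intermediate
19 | 2-[(3S,4R)-5,5-dimethoxy-3-methyl-4-(triethylsilyloxy)pentyl]-4,4,5,5-tetramethyl-1,3,2-dioxaborolane | COC(OC)[C@H](O[Si](CC)(CC)CC)[C@@H](C)CCB1OC(C)(C)C(C)(C)O1 | intermediate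
20 | 2-[(4S,5R)-6,6-dimethoxy-4-methyl-5-(triethylsilyloxy)hexyl]-4,4,5,5-tetramethyl-1,3,2-dioxaborolane | COC(OC)[C@H](O[Si](CC)(CC)CC)[C@@H](C)CCCB1OC(C)(C)C(C)(C)O1 | intermediate
21 | (2R,3S)-2-hydroxy-3-methyl-6-(4,4,5,5-tetramethyl-1,3,2-dioxaborolan-2-yl)hexanal | O=C[C@H](O)[C@@H](C)CCCB1OC(C)(C)C(C)(C)O1 | intermediate
22 | methyl (1S,3E,6E,8R,12S,13R,14R)-8-(diisopropylcarbamoyloxy)-13,14-dihydroxy-9-(pinacolboryl)-8,9-secocembra-3,6,15(17)-trien-16-oate | C=C(C(=O)OC)[C@H](C/C=C(\C)C/C=C/[C@@H](C)OC(=O)N(C(C)C)C(C)C)[C@@H](O)[C@H](O)[C@@H](C)CCCB1OC(C)(C)C(C)(C)O1 | intermediate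
23 | (1S,3E,6E,8R,12S,13R,14R)-8-(diisopropylcarbamoyloxy)-13-hydroxy-9-(pinacolboryl)-8,9-secocembra-3,6,15(17)-trien-16,14-olide | C=C1C(=O)O[C@@H]([C@H](O)[C@@H](C)CCCB2OC(C)(C)C(C)(C)O2)[C@H]1C/C=C(\C)C/C=C/[C@@H](C)OC(=O)N(C(C)C)C(C)C | intermediate
24 | 13-O-triethylsilyl ether of 23 | C=C1C(=O)O[C@@H]([C@H](O[Si](CC)(CC)CC)[C@@H](C)CCCB2OC(C)(C)C(C)(C)O2)[C@H]1C/C=C(\C)C/C=C/[C@@H](C)OC(=O)N(C(C)C)C(C)C | intermediate
25 | (1S,3E,6E,8R,12S,13R,14R)-8-(diisopropylcarbamoyloxy)-9-(pinacolboryl)-13-(triethylsilyloxy)-8,9-secocembra-3,6,15(17)-triene-14,16-diol | C[C@@H](OC(=O)N(C(C)C)C(C)C)/C=C/C/C(C)=C/C[C@@H](C(=C)CO)[C@@H](O)[C@H](O[Si](CC)(CC)CC)[C@@H](C)CCCB1OC(C)(C)C(C)(C)O1 | intermediate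
26 | 14,16-bis-O-trimethylsilyl ether of 25 | C[C@@H](OC(=O)N(C(C)C)C(C)C)/C=C/C/C(C)=C/C[C@@H](C(=C)CO[Si](C)(C)C)[C@@H](O[Si](C)(C)C)[C@H](O[Si](CC)(CC)CC)[C@@H](C)CCCB1OC(C)(C)C(C)(C)O1 | intermediate
27 | 8-lithio derivative of 26 (Li in place of H-8, 8R) | C[C@@]([Li])(OC(=O)N(C(C)C)C(C)C)/C=C/C/C(C)=C/C[C@@H](C(=C)CO[Si](C)(C)C)[C@@H](O[Si](C)(C)C)[C@H](O[Si](CC)(CC)CC)[C@@H](C)CCCB1OC(C)(C)C(C)(C)O1 | intermediate
28 | lithium boronate complex, fifteen-membered ring (B bonded to C8 and C9, pinacolato on B, carbamate still on C8, 8R) | C[C@@]1(OC(=O)N(C(C)C)C(C)C)/C=C/C/C(C)=C/C[C@@H](C(=C)CO[Si](C)(C)C)[C@@H](O[Si](C)(C)C)[C@H](O[Si](CC)(CC)CC)[C@@H](C)CCC[B-]12OC(C)(C)C(C)(C)O2.[Li+] | intermediate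
29 | (1S,3E,6E,8R,12S,13R,14R)-8-(pinacolboryl)-13-(triethylsilyloxy)-14,16-bis(trimethylsilyloxy)cembra-3,6,15(17)-triene | C[C@@]1(B2OC(C)(C)C(C)(C)O2)/C=C/C/C(C)=C/C[C@@H](C(=C)CO[Si](C)(C)C)[C@@H](O[Si](C)(C)C)[C@H](O[Si](CC)(CC)CC)[C@@H](C)CCC1 | intermediate
30 | (1S,3E,6E,8S,12S,13R,14R)-13-(triethylsilyloxy)cembra-3,6,15(17)-triene-8,14,16-triol | C[C@@]1(O)/C=C/C/C(C)=C/C[C@@H](C(=C)CO)[C@@H](O)[C@H](O[Si](CC)(CC)CC)[C@@H](C)CCC1 | intermediate
31 | (1S,3E,6E,8S,12S,13R,14R)-14,16-epoxy-13-(triethylsilyloxy)cembra-3,6,15(17)-triene-8,16-diol (lactol, both C16 epimers) | C=C1C(O)O[C@H]2[C@H](O[Si](CC)(CC)CC)[C@@H](C)CCC[C@](C)(O)/C=C/C/C(C)=C/C[C@@H]12 | intermediate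
32 | (1S,3E,6E,8S,12S,13R,14R)-8-hydroxy-13-(triethylsilyloxy)cembra-3,6,15(17)-trien-16,14-olide | C=C1C(=O)O[C@H]2[C@H](O[Si](CC)(CC)CC)[C@@H](C)CCC[C@](C)(O)/C=C/C/C(C)=C/C[C@@H]12 | intermediate
33 | (1S,3E,6E,8S,12S,13R,14R)-8,13-dihydroxycembra-3,6,15(17)-trien-16,14-olide | C=C1C(=O)O[C@H]2[C@H](O)[C@@H](C)CCC[C@](C)(O)/C=C/C/C(C)=C/C[C@@H]12 | intermediate
34 | (1S,3E,6E,8S,12S,13R,14R)-13-acetoxy-8-hydroxycembra-3,6,15(17)-trien-16,14-olide | C=C1C(=O)O[C@H]2[C@H](OC(C)=O)[C@@H](C)CCC[C@](C)(O)/C=C/C/C(C)=C/C[C@@H]12 | intermediate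
35 | (1S,3R,4R,6E,8S,12S,13R,14R)-13-acetoxy-3,4-epoxy-8-hydroxycembra-6,15(17)-dien-16,14-olide (CNP0202356.4) | C=C1C(=O)O[C@H]2[C@H](OC(C)=O)[C@@H](C)CCC[C@](C)(O)/C=C/C[C@@]3(C)O[C@@H]3C[C@@H]12 | target

**Step count and risks**

Total step count: 17. Longest linear sequence: 13 (steps 1–3, 5–7, 11–17).

Three steps most likely to fail:

Step 6 (hydroalumination and formaldehyde capture on a polyunsaturated, carbamate-bearing ynoate; risks are 1,2-reduction, isomerisation of the skipped CH2 and poor capture of CH2O). Fallback, from 9 back to 11: palladium-catalysed syn-hydrostannation of 9 (Bu3SnH, Pd(PPh3)4) gives methyl (2E,5E,8E,10R)-10-(diisopropylcarbamoyloxy)-6-methyl-2-(tributylstannyl)undeca-2,5,8-trienoate F1. Iododestannylation (I2, CH2Cl2, 0 °C) gives methyl (2E,5E,8E,10R)-10-(diisopropylcarbamoyloxy)-2-iodo-6-methylundeca-2,5,8-trienoate F2. Stille coupling of F2 with Bu3SnCH2OH (Pd(PPh3)4, dioxane, 80 °C) then gives 11, so the carbon–carbon bond to C17 is made by cross-coupling and not by an aluminium enolate.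

Step 14 (the proposed ring contraction; risks are slow deprotonation by LiTMP, oligomerisation, γ-borylation and reversal of the boronate complex before migration). Fallback with known chemistry, from 7 and 20 back to 33: C-silylate 7 (LiHMDS, TMSCl) to (R)-4-(trimethylsilyl)but-3-yn-2-yl N,N-diisopropylcarbamate F3. Run the established intermolecular lithiation–borylation of this secondary propargylic carbamate with 20 (sBuLi, TMEDA, Et2O, −78 °C; 20; warm; NaOH, H2O2; K2CO3, MeOH), which sets C8 and gives (3S,7S,8R)-9,9-dimethoxy-3,7-dimethyl-8-(triethylsilyloxy)non-1-yn-3-ol F4. Hydrozirconate F4 and couple it with 5 as in step 5 to methyl (5E,8E,10S,14S,15R)-10-hydroxy-16,16-dimethoxy-6,10,14-trimethyl-15-(triethylsilyloxy)hexadeca-5,8-dien-2-ynoate F5. Hydroxymethylate as in step 6 to methyl (2Z,5E,8E,10S,14S,15R)-10-hydroxy-2-(hydroxymethyl)-16,16-dimethoxy-6,10,14-trimethyl-15-(triethylsilyloxy)hexadeca-2,5,8-trienoate F6, and brominate as in step 7 to methyl (2E,5E,8E,10S,14S,15R)-2-(bromomethyl)-10-hydroxy-16,16-dimethoxy-6,10,14-trimethyl-15-(triethylsilyloxy)hexadeca-2,5,8-trienoate F7. Acid-resin hydrolysis gives methyl (2E,5E,8E,10S,14S,15R)-2-(bromomethyl)-10,15-dihydroxy-6,10,14-trimethyl-16-oxohexadeca-2,5,8-trienoate F8. The ring is then closed at C1–C14 by intramolecular indium Barbier allylation (THF/H2O, 2 mM), the macrocyclisation mode precedented for cembranolides, to methyl (1S,3E,6E,8S,12S,13R,14R)-8,13,14-trihydroxycembra-3,6,15(17)-trien-16-oate F9. PPTS lactonisation gives 33, which is acetylated as in the second stage of step 16.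

Step 17 (late epoxidation; risks are a catalyst-controlled face that is mismatched with the exposed face of the macrocyclic alkene, and over-oxidation at C6=C7). Fallback, from 34 back to 35: a two-stage, substrate-controlled halohydrin route. NBS in THF/H2O at 0 °C adds to the most electron-rich alkene with Markovnikov anti addition to give (1S,3S,4R,6E,8S,12S,13R,14R)-13-acetoxy-3-bromo-4,8-dihydroxycembra-6,15(17)-dien-16,14-olide F10. DBU in CH2Cl2 closes the oxirane by inversion at C3 to give 35. This places oxygen on the face opposite to the one first attacked by the electrophile, so it is complementary to a direct peracid epoxidation and independent of the chiral ketone.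

Further compounds
F1 | step 6 | methyl (2E,5E,8E,10R)-10-(diisopropylcarbamoyloxy)-6-methyl-2-(tributylstannyl)undeca-2,5,8-trienoate | COC(=O)/C([Sn](CCCC)(CCCC)CCCC)=C\C/C=C(\C)C/C=C/[C@@H](C)OC(=O)N(C(C)C)C(C)C
F2 | step 6 | methyl (2E,5E,8E,10R)-10-(diisopropylcarbamoyloxy)-2-iodo-6-methylundeca-2,5,8-trienoate | COC(=O)/C(I)=C\C/C=C(\C)C/C=C/[C@@H](C)OC(=O)N(C(C)C)C(C)C
F3 | step 14 | (R)-4-(trimethylsilyl)but-3-yn-2-yl N,N-diisopropylcarbamate | C[C@@H](OC(=O)N(C(C)C)C(C)C)C#C[Si](C)(C)C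
F4 | step 14 | (3S,7S,8R)-9,9-dimethoxy-3,7-dimethyl-8-(triethylsilyloxy)non-1-yn-3-ol | C#C[C@@](C)(O)CCC[C@H](C)[C@@H](O[Si](CC)(CC)CC)C(OC)OC
F5 | step 14 | methyl (5E,8E,10S,14S,15R)-10-hydroxy-16,16-dimethoxy-6,10,14-trimethyl-15-(triethylsilyloxy)hexadeca-5,8-dien-2-ynoate | COC(=O)C#CC/C=C(\C)C/C=C/[C@@](C)(O)CCC[C@H](C)[C@@H](O[Si](CC)(CC)CC)C(OC)OC
F6 | step 14 | methyl (2Z,5E,8E,10S,14S,15R)-10-hydroxy-2-(hydroxymethyl)-16,16-dimethoxy-6,10,14-trimethyl-15-(triethylsilyloxy)hexadeca-2,5,8-trienoate | COC(=O)/C(CO)=C\C/C=C(\C)C/C=C/[C@@](C)(O)CCC[C@H](C)[C@@H](O[Si](CC)(CC)CC)C(OC)OC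
F7 | step 14 | methyl (2E,5E,8E,10S,14S,15R)-2-(bromomethyl)-10-hydroxy-16,16-dimethoxy-6,10,14-trimethyl-15-(triethylsilyloxy)hexadeca-2,5,8-trienoate | COC(=O)/C(CBr)=C\C/C=C(\C)C/C=C/[C@@](C)(O)CCC[C@H](C)[C@@H](O[Si](CC)(CC)CC)C(OC)OC
F8 | step 14 | methyl (2E,5E,8E,10S,14S,15R)-2-(bromomethyl)-10,15-dihydroxy-6,10,14-trimethyl-16-oxohexadeca-2,5,8-trienoate | COC(=O)/C(CBr)=C\C/C=C(\C)C/C=C/[C@@](C)(O)CCC[C@H](C)[C@@H](O)C=O
F9 | step 14 | methyl (1S,3E,6E,8S,12S,13R,14R)-8,13,14-trihydroxycembra-3,6,15(17)-trien-16-oate | COC(=O)C(=C)[C@@H]1C/C=C(\C)C/C=C/[C@@](C)(O)CCC[C@H](C)[C@@H](O)[C@@H]1O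
F10 | step 17 | (1S,3S,4R,6E,8S,12S,13R,14R)-13-acetoxy-3-bromo-4,8-dihydroxycembra-6,15(17)-dien-16,14-olide | C=C1C(=O)O[C@H]2[C@H](OC(C)=O)[C@@H](C)CCC[C@](C)(O)/C=C/C[C@@](C)(O)[C@@H](Br)C[C@@H]12
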